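**Retrosynthetic overview**
1. The target is released by global desilylation of its tris-TBS ether. The diene is cut at the alkene next to the isochromenone (Horner–Wadsworth–Emmons) into an isochromenon-3-ylmethyl phosphonate and a (2E)-3-(oxolan-2-yl)propenal.
2. The propenal comes from the oxolane-2-carbaldehyde by a two-carbon Wittig homologation; the aldehyde comes from the primary alcohol of a 2,3,5-trisubstituted oxolane.
3. The strategy rests on oxolane C5, the methyl-bearing carbon bonded to ring oxygen O1, with the methyl cis to the C2 chain and trans to the C3 oxygen. The O1–C5 bond and this stereocenter are made together by reductive cycloetherification of a γ-hydroxy methyl ketone from 2-deoxy-D-ribonolactone and MeLi; C2 and C3 come from the sugar.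
4. The phosphonate comes from methyl orsellinate by ring chlorination, lateral lithiation and acylation with a chloroacetyl Weinreb amide, acid cyclodehydration to the isochromenone, silylation and Arbuzov reaction.
5. Ring order: oxolane first (step 4), then the pyranone ring of the isochromenone (step 11); the benzene ring is bought.

Key step: step 4

Remark: the methyllithium adduct of the lactone is a ring–chain tautomeric mixture; it is written as the open hydroxy ketone, and its ring-closed hemiketal is counted as an intermediate of the key step. Abbreviations: TBS = tert-butyldimethylsilyl, MOM = methoxymethyl.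

**Route**

Step 1
Reactants: 1 2-deoxy-D-ribose
Product: 2 2-deoxy-D-ribono-1,4-lactone [(4S,5R)-4-hydroxy-5-(hydroxymethyl)oxolan-2-one]
Conditions: Br2, H2O, rt
Reagents that add atoms: none
Why: Bromine-water oxidation of an aldose hemiacetal to the aldono-1,4-lactone is a classical reaction that touches only C1, so the two carbinol stereocenters of the sugar are carried over unchanged.

Step 2
Reactants: 2 2-deoxy-D-ribono-1,4-lactone
Product: 3 (4S,5R)-4-(TBSO)-5-[(TBSO)methyl]oxolan-2-one
Conditions: TBSCl, imidazole, DMF, rt
Reagents that add atoms: tert-butyldimethylsilyl chloride, CC(C)(C)[Si](C)(C)Cl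
Why: Silyl ether formation with TBSCl and imidazole should protect the primary and the secondary hydroxyl alike, giving a lactone with no acidic O–H for the organolithium step.

Step 3
Reactants: 3 bis-TBS lactone; 4 methyllithium
Product: 5 (4S,5R)-4,6-bis(TBSO)-5-hydroxyhexan-2-one
Conditions: MeLi (1.1 equiv), THF, −78 °C; AcOH quench at −78 °C
Reagents that add atoms: none
Why: Organolithium addition to a γ-lactone should stop after one addition because the lithium alkoxide of the tetrahedral adduct does not open to the ketone at −78 °C, and the cold acetic acid quench then releases the hydroxy ketone without touching the two stereocenters.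

Step 4
Reactants: 5 (4S,5R)-4,6-bis(TBSO)-5-hydroxyhexan-2-one
Product: 8 (2R,3S,5S)-3-(tert-butyldimethylsilyloxy)-2-[(tert-butyldimethylsilyloxy)methyl]-5-methyloxolane, via cyclic hemiketal 6 (not isolated), via oxocarbenium ion 7 (not isolated)
Conditions: Et3SiH (3 equiv), BF3·OEt2 (2 equiv), CH2Cl2, −78 to −40 °C; NaHCO3 quench
Reagents that add atoms: none
Why: The open tautomer closes by 5-exo-trig hemiketalization (the C5 hydroxyl oxygen adds to the ketone carbon, forming the O1–C5 bond of the oxolane), BF3·OEt2 ionizes hemiketal 6 to the cyclic oxocarbenium ion 7, and Et3SiH reduces 7 irreversibly by hydride transfer. This is the ionic-hydrogenation (reductive C-glycosidation) protocol established for ketofuranose hemiketals made from 2-deoxyribonolactone and organolithium reagents. The single new stereocenter, C5, is fixed by the conformation of 7: the envelope holding the C3 silyloxy group pseudoaxial is preferred and the silane attacks on its inside face, syn to that oxygen, so the methyl group ends up trans to the C3–O bond and cis to the C2 substituent, which is (5S). The step needs facial selectivity, and this is secured because attack anti to the C2 CH2OTBS arm points the same way as the C3-oxygen effect. It also needs both silyl ethers to survive the Lewis acid, which the low temperature should ensure. C2 and C3 come unchanged from the sugar, so the absolute configuration is that of the starting pentose.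

Step 5
Reactants: 8 bis-TBS oxolane
Product: 9 [(2R,3S,5S)-3-(TBSO)-5-methyloxolan-2-yl]methanol
Conditions: TFA–H2O–THF (1:1:4), 0 °C
Reagents that add atoms: none
Why: Acid-catalysed hydrolytic desilylation is much faster for the unhindered primary silyl ether than for the secondary one flanked by two ring substituents, the selectivity known from 3′,5′-bis-silylated nucleosides.

Step 6
Reactants: 9 primary alcohol
Product: 10 (2S,3S,5S)-3-(TBSO)-5-methyloxolane-2-carbaldehyde
Conditions: Dess–Martin periodinane (1,1,1-triacetoxy-1,1-dihydro-1,2-benziodoxol-3(1H)-one), NaHCO3, CH2Cl2, 0 °C to rt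
Reagents that add atoms: none
Why: Dess–Martin oxidation of a primary alcohol under bicarbonate buffering should give the aldehyde without epimerizing the adjacent C2 stereocenter or eliminating the β-silyloxy group (the descriptor at C2 changes only because the formyl group outranks C3).

Step 7
Reactants: 10 oxolane-2-carbaldehyde; 11 (triphenylphosphoranylidene)acetaldehyde
Product: 12 (2E)-3-[(2R,3S,5S)-3-(TBSO)-5-methyloxolan-2-yl]prop-2-enal
Conditions: Ph3P=CHCHO (1.2 equiv), toluene, 70 °C
Reagents that add atoms: none
Why: Wittig olefination with the stabilized formylmethylene ylide is a reliable two-carbon homologation that should give the E enal, and the weakly basic ylide leaves the C2 stereocenter intact.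

Step 8
Reactants: 13 methyl 2,4-dihydroxy-6-methylbenzoate (methyl orsellinate)
Product: 14 methyl 3-chloro-4,6-dihydroxy-2-methylbenzoate
Conditions: SO2Cl2 (1.0 equiv), Et2O, 0 °C
Reagents that add atoms: sulfuryl chloride, O=S(=O)(Cl)Cl
Why: Electrophilic aromatic chlorination of methyl orsellinate with SO2Cl2 is expected at C5, ortho to the free 4-hydroxyl and para to the ester-chelated 2-hydroxyl, rather than at the more crowded C3 between the two oxygens.

Step 9
Reactants: 14 methyl 3-chloro-4,6-dihydroxy-2-methylbenzoate
Product: 15 methyl 3-chloro-4,6-bis(methoxymethoxy)-2-methylbenzoate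
Conditions: NaH, MOMCl, DMF, 0 °C to rt
Reagents that add atoms: chloromethyl methyl ether, COCCl
Why: Williamson-type O-alkylation of both phenoxides with MOMCl masks the acidic O–H groups as ethers that tolerate LiN(iPr)2.

Step 10
Reactants: 15 bis-MOM toluate; 16 2-chloro-N-methoxy-N-methylacetamide
Product: 18 methyl 3-chloro-2-(3-chloro-2-oxopropyl)-4,6-bis(methoxymethoxy)benzoate, via benzylic lithium reagent 17 (not isolated)
Conditions: LiN(iPr)2 (1.1 equiv), THF, −78 °C; then 16, −78 °C; AcOH quench
Reagents that add atoms: none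
Why: Lateral (benzylic) lithiation of an ortho-toluate followed by Weinreb ketone synthesis should give the chloromethyl ketone, since the chelated tetrahedral adduct survives until the quench and so prevents a second addition or enolization of the product.

Step 11
Reactants: 18 chloromethyl keto ester
Product: 20 5-chloro-3-(chloromethyl)-6,8-dihydroxy-1H-isochromen-1-one, via dihydroxy keto ester 19 (not isolated)
Conditions: HCl (3 M in MeOH), 40 °C; then evaporate; p-toluenesulfonic acid monohydrate (0.2 equiv), toluene–1,4-dioxane, reflux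
Reagents that add atoms: none
Why: Acidic methanolysis removes both MOM acetals, and acid-catalysed cyclodehydration of the resulting 2-(2-oxoalkyl)benzoate (enol lactonization with loss of methanol) should close the pyranone ring of the isochromenone, the conjugated endocyclic C3=C4 isomer being the thermodynamic product.

Step 12
Reactants: 20 dihydroxy chloromethyl isochromenone
Product: 21 6,8-bis(TBSO)-5-chloro-3-(chloromethyl)-1H-isochromen-1-one
Conditions: TBSOTf (2.4 equiv), 2,6-lutidine, CH2Cl2, 0 °C
Reagents that add atoms: tert-butyldimethylsilyl trifluoromethanesulfonate, CC(C)(C)[Si](C)(C)OS(=O)(=O)C(F)(F)F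
Why: Silylation with TBSOTf and the non-nucleophilic base 2,6-lutidine should cap both phenols, the hydrogen-bonded 8-hydroxyl included, without displacing the allylic chloride.

Step 13
Reactants: 21 bis-TBS chloromethyl isochromenone
Product: 22 diethyl {[6,8-bis(TBSO)-5-chloro-1-oxo-1H-isochromen-3-yl]methyl}phosphonate
Conditions: P(OEt)3 (neat), 130 °C
Reagents that add atoms: triethyl phosphite, CCOP(OCC)OCC
Why: Michaelis–Arbuzov reaction of the activated allylic chloride with triethyl phosphite should give the phosphonate by SN2 attack of phosphorus and loss of chloroethane under neutral conditions that the aryl silyl ethers tolerate.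

Step 14
Reactants: 22 isochromenonylmethyl phosphonate; 12 oxolanyl propenal
Product: 24 6,8-bis(TBSO)-3-{(1E,3E)-4-[(2R,3S,5S)-3-(TBSO)-5-methyloxolan-2-yl]buta-1,3-dien-1-yl}-5-chloro-1H-isochromen-1-one, via sodium phosphonate carbanion 23 (not isolated)
Conditions: NaN(SiMe3)2 (1.0 equiv), THF, −78 °C; then 12, −78 to 0 °C
Reagents that add atoms: none
Why: Horner–Wadsworth–Emmons olefination, in which the carbanion (stabilized by the phosphoryl group and by vinylogous conjugation through C3=C4 and the arene to the lactone carbonyl) adds 1,2 to the enal and reversible addition followed by syn elimination should give the new alkene as the E isomer, completing the E,E-diene.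

Step 15
Reactants: 24 tris-TBS ether
Product: 25 5-chloro-6,8-dihydroxy-3-{(1E,3E)-4-[(2R,3S,5S)-3-hydroxy-5-methyloxolan-2-yl]buta-1,3-dien-1-yl}-1H-isochromen-1-one (CNP0086741.1)
Conditions: HF·pyridine, pyridine, THF, 0 °C to rt
Reagents that add atoms: none
Why: Fluoride-mediated cleavage of the two aryl silyl ethers and of the secondary alkyl silyl ether with buffered HF·pyridine should release the target under conditions too mild to ionize the dienylic C2–O1 bond, open the lactone or touch the aryl chloride.

**Compound list**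
1 | 2-deoxy-D-ribose | O=CC[C@H](O)[C@H](O)CO | starting material
2 | 2-deoxy-D-ribono-1,4-lactone, (4S,5R)-4-hydroxy-5-(hydroxymethyl)oxolan-2-one | O=C1C[C@H](O)[C@@H](CO)O1 | intermediate
3 | (4S,5R)-4-(tert-butyldimethylsilyloxy)-5-[(tert-butyldimethylsilyloxy)methyl]oxolan-2-one | O=C1C[C@H](O[Si](C)(C)C(C)(C)C)[C@@H](CO[Si](C)(C)C(C)(C)C)O1 | intermediate
4 | methyllithium | [Li]C | starting material
5 | (4S,5R)-4,6-bis(tert-butyldimethylsilyloxy)-5-hydroxyhexan-2-one | CC(=O)C[C@H](O[Si](C)(C)C(C)(C)C)[C@H](O)CO[Si](C)(C)C(C)(C)C | intermediate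
6 | (4S,5R)-4-(tert-butyldimethylsilyloxy)-5-[(tert-butyldimethylsilyloxy)methyl]-2-methyloxolan-2-ol (cyclic hemiketal, both C2 epimers) | CC1(O)C[C@H](O[Si](C)(C)C(C)(C)C)[C@@H](CO[Si](C)(C)C(C)(C)C)O1 | intermediate
7 | (2R,3S)-3-(tert-butyldimethylsilyloxy)-2-[(tert-butyldimethylsilyloxy)methyl]-5-methyl-3,4-dihydro-2H-furan-1-ium (oxocarbenium ion) | CC1=[O+][C@H](CO[Si](C)(C)C(C)(C)C)[C@@H](O[Si](C)(C)C(C)(C)C)C1 | intermediate
8 | (2R,3S,5S)-3-(tert-butyldimethylsilyloxy)-2-[(tert-butyldimethylsilyloxy)methyl]-5-methyloxolane | C[C@H]1C[C@H](O[Si](C)(C)C(C)(C)C)[C@@H](CO[Si](C)(C)C(C)(C)C)O1 | intermediate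
9 | [(2R,3S,5S)-3-(tert-butyldimethylsilyloxy)-5-methyloxolan-2-yl]methanol | C[C@H]1C[C@H](O[Si](C)(C)C(C)(C)C)[C@@H](CO)O1 | intermediate
10 | (2S,3S,5S)-3-(tert-butyldimethylsilyloxy)-5-methyloxolane-2-carbaldehyde | C[C@H]1C[C@H](O[Si](C)(C)C(C)(C)C)[C@@H](C=O)O1 | intermediate
11 | (triphenylphosphoranylidene)acetaldehyde | O=CC=P(c1ccccc1)(c1ccccc1)c1ccccc1 | starting material
12 | (2E)-3-[(2R,3S,5S)-3-(tert-butyldimethylsilyloxy)-5-methyloxolan-2-yl]prop-2-enal | C[C@H]1C[C@H](O[Si](C)(C)C(C)(C)C)[C@@H](/C=C/C=O)O1 | intermediate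
13 | methyl 2,4-dihydroxy-6-methylbenzoate (methyl orsellinate) | COC(=O)c1c(C)cc(O)cc1O | starting material
14 | methyl 3-chloro-4,6-dihydroxy-2-methylbenzoate | COC(=O)c1c(C)c(Cl)c(O)cc1O | intermediate
15 | methyl 3-chloro-4,6-bis(methoxymethoxy)-2-methylbenzoate | COC(=O)c1c(C)c(Cl)c(OCOC)cc1OCOC | intermediate
16 | 2-chloro-N-methoxy-N-methylacetamide | ClCC(=O)N(C)OC | starting material
17 | [2-chloro-6-(methoxycarbonyl)-3,5-bis(methoxymethoxy)phenyl]methyllithium | [Li]Cc1c(Cl)c(OCOC)cc(OCOC)c1C(=O)OC | intermediate
18 | methyl 3-chloro-2-(3-chloro-2-oxopropyl)-4,6-bis(methoxymethoxy)benzoate | COC(=O)c1c(CC(=O)CCl)c(Cl)c(OCOC)cc1OCOC | intermediate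
19 | methyl 3-chloro-2-(3-chloro-2-oxopropyl)-4,6-dihydroxybenzoate | COC(=O)c1c(CC(=O)CCl)c(Cl)c(O)cc1O | intermediate
20 | 5-chloro-3-(chloromethyl)-6,8-dihydroxy-1H-isochromen-1-one | O=c1oc(CCl)cc2c(Cl)c(O)cc(O)c12 | intermediate
21 | 6,8-bis(tert-butyldimethylsilyloxy)-5-chloro-3-(chloromethyl)-1H-isochromen-1-one | O=c1oc(CCl)cc2c(Cl)c(O[Si](C)(C)C(C)(C)C)cc(O[Si](C)(C)C(C)(C)C)c12 | intermediate
22 | diethyl {[6,8-bis(tert-butyldimethylsilyloxy)-5-chloro-1-oxo-1H-isochromen-3-yl]methyl}phosphonate | CCOP(=O)(OCC)Cc1cc2c(Cl)c(O[Si](C)(C)C(C)(C)C)cc(O[Si](C)(C)C(C)(C)C)c2c(=O)o1 | intermediate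
23 | sodium salt of the α-carbanion of phosphonate 22 | [Na+].CCOP(=O)(OCC)[CH-]c1cc2c(Cl)c(O[Si](C)(C)C(C)(C)C)cc(O[Si](C)(C)C(C)(C)C)c2c(=O)o1 | intermediate
24 | 6,8-bis(tert-butyldimethylsilyloxy)-3-{(1E,3E)-4-[(2R,3S,5S)-3-(tert-butyldimethylsilyloxy)-5-methyloxolan-2-yl]buta-1,3-dien-1-yl}-5-chloro-1H-isochromen-1-one | C[C@H]1C[C@H](O[Si](C)(C)C(C)(C)C)[C@@H](/C=C/C=C/c2cc3c(Cl)c(O[Si](C)(C)C(C)(C)C)cc(O[Si](C)(C)C(C)(C)C)c3c(=O)o2)O1 | intermediate
25 | 5-chloro-6,8-dihydroxy-3-{(1E,3E)-4-[(2R,3S,5S)-3-hydroxy-5-methyloxolan-2-yl]buta-1,3-dien-1-yl}-1H-isochromen-1-one | C[C@H]1C[C@H](O)[C@@H](/C=C/C=C/c2cc3c(Cl)c(O)cc(O)c3c(=O)o2)O1 | target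

**Step count**
Total: 15 steps. Longest linear sequence: 9 steps (steps 1–7, 14 and 15); the aromatic branch is steps 8–13.

**Steps most likely to fail**

Step 4. Hydride delivery to the oxocarbenium ion may be incompletely face-selective, the primary silyl ether may be cleaved by BF3, or the ion may lose a proton to an enol ether. Fallback, setting out from 5 and returning at 8: C5 is set by reagent control and the ring is closed by substitution instead of reduction. The open ketone tautomer of 5 is reduced with BH3·SMe2 and the catalyst (S)-1-methyl-3,3-diphenyltetrahydro-1H,3H-pyrrolo[1,2-c][1,3,2]oxazaborole (Corey–Bakshi–Shibata reduction) to (2R,4S,5R)-4,6-bis(tert-butyldimethylsilyloxy)hexane-2,5-diol F1, any C2 epimer being removed by chromatography. Mitsunobu cyclodehydration (PPh3, diisopropyl azodicarboxylate, THF, 0 °C) should then activate the less hindered methyl carbinol, and the C5 hydroxyl displaces it with inversion (5-exo-tet) to give 8.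

Step 10. The benzylic anion may abstract a proton from the acidic α-CH2 of the chloroacetamide, or displace its chloride, instead of adding to the amide carbonyl. Fallback, setting out from 15 and returning at 22: the lithiated toluate is acylated with commercial 2-(tert-butyldimethylsilyloxy)-N-methoxy-N-methylacetamide, which has no leaving group and a less acidic α-position, to give methyl 2-[3-(tert-butyldimethylsilyloxy)-2-oxopropyl]-3-chloro-4,6-bis(methoxymethoxy)benzoate F2. The acid treatment of step 11 (HCl in MeOH, then p-toluenesulfonic acid monohydrate in hot toluene–dioxane) should remove the MOM and silyl groups and cyclize to 5-chloro-6,8-dihydroxy-3-(hydroxymethyl)-1H-isochromen-1-one F3. Appel bromination of the primary allylic alcohol (CBr4, PPh3, THF–MeCN, 0 °C) gives 3-(bromomethyl)-5-chloro-6,8-dihydroxy-1H-isochromen-1-one F4. Silylation (TBSOTf, 2,6-lutidine) gives 3-(bromomethyl)-6,8-bis(tert-butyldimethylsilyloxy)-5-chloro-1H-isochromen-1-one F5, and Arbuzov reaction with P(OEt)3 at 110 °C gives 22.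

Step 14. The new alkene may form with incomplete E selectivity, and the base may deprotonate the enal at its γ-position, which would epimerize oxolane C2 or expel the C3 silyloxy group. Fallback, setting out from 21 and returning at 24: chloride 21 is heated with PPh3 in toluene to give {[6,8-bis(tert-butyldimethylsilyloxy)-5-chloro-1-oxo-1H-isochromen-3-yl]methyl}triphenylphosphonium chloride F6. Its less basic ylide (NaN(SiMe3)2, THF, −78 °C) is combined with enal 12 in a Wittig reaction. The E/Z mixture at the new alkene is then converged to the E,E-diene 24 by equilibration with catalytic I2 in CH2Cl2 in daylight.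

**Further compounds**
F1 | step 4 | (2R,4S,5R)-4,6-bis(tert-butyldimethylsilyloxy)hexane-2,5-diol | C[C@@H](O)C[C@H](O[Si](C)(C)C(C)(C)C)[C@H](O)CO[Si](C)(C)C(C)(C)C
F2 | step 10 | methyl 2-[3-(tert-butyldimethylsilyloxy)-2-oxopropyl]-3-chloro-4,6-bis(methoxymethoxy)benzoate | COC(=O)c1c(CC(=O)CO[Si](C)(C)C(C)(C)C)c(Cl)c(OCOC)cc1OCOC
F3 | step 10 | 5-chloro-6,8-dihydroxy-3-(hydroxymethyl)-1H-isochromen-1-one | O=c1oc(CO)cc2c(Cl)c(O)cc(O)c12
F4 | step 10 | 3-(bromomethyl)-5-chloro-6,8-dihydroxy-1H-isochromen-1-one | O=c1oc(CBr)cc2c(Cl)c(O)cc(O)c12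
F5 | step 10 | 3-(bromomethyl)-6,8-bis(tert-butyldimethylsilyloxy)-5-chloro-1H-isochromen-1-one | O=c1oc(CBr)cc2c(Cl)c(O[Si](C)(C)C(C)(C)C)cc(O[Si](C)(C)C(C)(C)C)c12
F6 | step 14 | {[6,8-bis(tert-butyldimethylsilyloxy)-5-chloro-1-oxo-1H-isochromen-3-yl]methyl}triphenylphosphonium chloride | O=c1oc(C[P+](c2ccccc2)(c2ccccc2)c2ccccc2)cc2c(Cl)c(O[Si](C)(C)C(C)(C)C)cc(O[Si](C)(C)C(C)(C)C)c12.[Cl-]
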